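(The earlier runs and the new flask are simulated for substances that don't exist.)

- A small charge of X, such as the 0.0060 M of beta, can use only 8.00% of the D beside it if each E or L costs one D, as I assumed. So I reckoned cD as the charge minus that correction.

| flask | X | D | J | remark | time |
|---|---|---|---|---|---|
| summer | 0.0039 M | 0.075 M | 5 mM (in portions, 2) | run made earlier; portions every 3.0 h |  |
| spring | 0.12 M | 0.075 M | 5 mM (in portions, 2) | run made earlier; portions every 3.0 h |  |
| beta | 0.0060 M | 0.0750 M | 5.0 mM (in portions, 2) | the portions of J follow each other after 3.0 h, the first at the start | 6.0 h |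
| theta | 0.015 M | 0.0750 M | 5.0 mM (in portions, 2) | the portions of J follow each other after 3.0 h, the first at the start | 6.0 h |
| alpha | 0.050 M | 0.0750 M | 5.0 mM (in portions, 2) | the portions of J follow each other after 3.0 h, the first at the start | 6.0 h |
| epsilon | 0.15 M | 0.0750 M | 5.0 mM (in portions, 2) | the portions of J follow each other after 3.0 h, the first at the start | 6.0 h |

| run | time / h | E / % | L / % | X / % |
|---|---|---|---|---|
| summer | 0.667 | 20.8 | 20.6 | 58.7 |
| summer | 1.33 | 22.9 | 33.8 | 44.0 |
| summer | 2.00 | 22.6 | 43.4 | 35.3 |
| summer | 3.00 | 16.1 | 53.8 | 28.2 |
| summer | 4.00 | 12.8 | 65.6 | 21.2 |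
| spring | 0.333 | 8.3 | 8.7 | 81.2 |
| spring | 0.500 | 9.8 | 12.9 | 77.4 |
| spring | 1.00 | 13.4 | 20.3 | 66.6 |
| spring | 1.50 | 11.4 | 26.1 | 61.4 |
| spring | 2.50 | 9.4 | 34.8 | 54.8 |
| spring | 4.00 | 6.5 | 42.7 | 52.2 |

(each reading ± 1 percentage point)

- a step back or a flat step of under half a point counts as no turn
- a reading or a percentage of E counts all its forms, free or not
- "hardly changes" means that all values lie within two and a half points (for a concentration: within two and a half percent of the largest)

- share of E in all that became E or L for beta, theta, alpha, epsilon, in this order
- how that number moves from the first to the last of them (hardly changes / rises, then falls / falls, then rises / rises all the way / falls all the way)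

- In the first instants of summer, E and L rose side by side, at 20.8% and 20.6% after 0.667 h. In the middle of summer, E turned and followed X down while L kept climbing, so I read late E as a partner of X and D rather than as a kept product.
- I tested this with the late quotient Q, a mass-action quotient: the amount of E (bound forms counted) divided by the amount of X and by cD. At the last summer reading cD was 0.0719 M and E/X was 0.604. At the last spring reading cD was 0.0160 M and E/X was 0.125. The two quotients, 8.39 M⁻¹ and 7.80 M⁻¹, lay close together although cD differed widely, so as a reading I took their mean, 8.10 M⁻¹.
- For the end of beta I let the pool X + E shrink at the summer rate, 0.265 h⁻¹, a pseudo-first-order decay, which left 20.0% at 6.0 h. With cD near 0.0702 M, Q split that pool into X 12.8% and E 7.26%, a share of 8.32%.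
- In epsilon, D is the limiting reagent, since it covers 50.0% of the X charged. Spring's cD had been falling at 0.213 h⁻¹. I scaled that rate and the clock by the ratio of the X charges, so my estimate for epsilon put spring's last cD at 3.20 h and carried it on at 0.266 h⁻¹ to 0.007579 M. From that estimate the balance gave me X 55.1%, Q gave me E 3.38%, and my share for epsilon came to 7.52%.
- My two ends differed by 0.8 percentage points, which by the given rule counts as hardly changes, provided theta and alpha, which I did not reckon, lie between them. The forecast differed from this, with 7.5%, 8%, 9.5% and 17%, rises all the way, and it gave as the ground for its last point that “D runs out at about 40% conversion with E still present”.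
- The flask gave 9.86%, 9.92%, 9.90% and 7.29%: the share falls all the way.

    X + D → L (k = 5.40 M⁻¹ h⁻¹)
    X + D + J ⇌ E + J, rate k2*[X]*[D]*[J] forward; the back reaction follows from the equilibrium constant (K = 5.60 M⁻¹, k = 3500 M⁻² h⁻¹)
    J + E ⇌ G, settled at all times (K = 91.0 M⁻¹)
    X + J → Z (k = 0.490 M⁻¹ h⁻¹)

- At 6.00 h epsilon held X 54.3% of its charge and D 9.25% of its own. Q applied to those amounts gave E 3.05%, against the flask's 3.31% with G counted in. The same step on beta, with X 13.4% and D 93.1%, gave E 7.60%, against the flask's 8.51% with G counted in.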